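**Plan**

- Labels: ring A is the arene (going round from the bridge-bearing carbon: OMe, H, OH, acetyl, OH). Ring B is the triketone ring (B1 carries the CH2 bridge, B2, B4 and B6 carry oxygen, B3 is CMe2, B5 carries the acetyl group).
- Retrosynthesis: the two phenols beside the aryl ketone are masked as methyl ethers, the two C–acetyl bonds (one on ring A, one at B5) are cut, and the ring B oxygens at B4 and B6 are masked as enol ethers. Ring B is then cut at B1–B2 and B5–B6 (with B2–B3 opened and closed again) into a 4,4-dimethylcyclobutenone and a siloxyalkyne that already carries ring A.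
- Enabling feature: B3 of ring B is a quaternary CMe2 carbon between the oxygenated carbons B2 and B4. Ring B therefore sits at the oxidation level of a 3,5-dioxygenated 6,6-dimethylcyclohexa-2,4-dienone, where a vinylketene–alkyne annulation must stop when the ring-closing terminus has no hydrogen.
- Forward: ring A is bought as 2,4,6-trimethoxyphenylacetic acid and its side chain is homologated to a siloxyalkyne. Dimethylketene and ethoxyacetylene give the cyclobutenone, and heating the two partners forms ring B. Hydrolysis, double C-acetylation and chelation-directed bis-demethylation finish the synthesis.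
- Stereochemistry: the target has no stereocentre. The only geometric issue is the central double bond of a transient dienylketene, which corrects itself through reversible ring opening.

Key step: step 4

Remark on the chemistry: the target is a cyclic β-triketone written as one enol tautomer; the tautomers interconvert freely, so each ring B compound is drawn in one convenient enol form and counted as one compound.

**Step 1**
Reactants: 1 2-(2,4,6-trimethoxyphenyl)acetic acid
Product: 2 methyl 2-(2,4,6-trimethoxyphenyl)acetate
Conditions: MeOH, H2SO4 (cat.), reflux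
Reagents that add atoms: methanol, CO
Why: Fischer esterification of an unhindered arylacetic acid should proceed cleanly and gives the methyl ester, the substrate class on which the homologation of step 2 is established.

**Step 2**
Reactants: 2 methyl 2-(2,4,6-trimethoxyphenyl)acetate
Product: 5 triisopropyl{[3-(2,4,6-trimethoxyphenyl)prop-1-yn-1-yl]oxy}silane, via lithium dibromoenolate 3 (not isolated), via lithium ynolate 4 (not isolated)
Conditions: CH2Br2, lithium 2,2,6,6-tetramethylpiperidide, THF, −78 °C; then 2; LiN(SiMe3)2, −78 → −20 °C; n-BuLi, −78 °C → rt; iPr3SiCl, −78 → 0 °C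
Reagents that add atoms: dibromomethane, BrCBr; triisopropylsilyl chloride, CC(C)[Si](Cl)(C(C)C)C(C)C
Why: This is the Kowalski ester homologation stopped at the ynolate, in which LiCHBr2 adds to the ester, the adduct collapses to dibromoenolate 3, bromine–lithium exchange triggers 1,2-migration of the arylmethyl group to give ynolate 4, and the bulky iPr3SiCl silylates the ynolate on oxygen to give a storable siloxyalkyne.

**Step 3**
Reactants: 6 isobutyryl chloride; 7 ethoxyacetylene
Product: 9 3-ethoxy-4,4-dimethylcyclobut-2-en-1-one, via dimethylketene 8 (not isolated)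
Conditions: Et3N, Et2O, 0 °C → reflux
Reagents that add atoms: none
Why: Et3N dehydrochlorinates the acid chloride to dimethylketene 8, which is trapped in a ketene–alkoxyalkyne [2+2] cycloaddition where the nucleophilic CH terminus of ethoxyacetylene bonds to the ketene carbonyl carbon, so the 3-ethoxy-4,4-dimethyl regioisomer should result.

**Step 4**
Reactants: 9 3-ethoxy-4,4-dimethylcyclobut-2-en-1-one; 5 triisopropyl{[3-(2,4,6-trimethoxyphenyl)prop-1-yn-1-yl]oxy}silane
Product: 13 5-ethoxy-6,6-dimethyl-3-[(triisopropylsilyl)oxy]-2-(2,4,6-trimethoxybenzyl)cyclohexa-2,4-dien-1-one, via vinylketene 10 (not isolated), via vinylcyclobutenone 11 (not isolated), via dienylketene 12 (not isolated)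
Conditions: toluene (0.02 M in 5), 130 °C, sealed tube, slow addition of 9 (1.5 equiv)
Reagents that add atoms: none
Why: Proposed new method: thermal conrotatory 4π opening of 9 breaks B2–B3 and gives vinylketene 10, whose ketene C=C undergoes a [2+2] cycloaddition with the siloxyalkyne (the nucleophilic benzyl-bearing alkyne carbon attacks the ketene carbonyl carbon, forming B1–B2 and then B5–B6) to give 11; a second 4π opening of 11 gives dienylketene 12, and a thermal disrotatory 6π electrocyclisation of the ketene carbon B2 onto the CMe2 terminus B3 closes the six-membered ring B. The closest known reaction type is the Danheiser benzannulation of cyclobutenones with siloxyalkynes, which passes through the same four pericyclic events but ends in a resorcinol, supported by the well-known thermal closure of dienylketenes to 6,6-disubstituted cyclohexa-2,4-dienones. Here B3 carries two methyl groups and no hydrogen, so the cyclohexadienone cannot tautomerise to a phenol and should be the end point. No stereocentre remains in the product (the one in 11 is lost on ring opening); the ethoxyvinyl group must lie cis to the ketene on the central double bond of 12, and reversible opening of 11 should funnel material through that isomer because only it is drained by cyclisation. The required regiochemistry (benzyl carbon next to the B2 carbonyl, siloxy carbon next to B5) is secured by the polarisation of the siloxyalkyne against the electrophilic ketene carbon, and slow addition of 9 at high dilution should keep the ketene concentration low enough for capture by the alkyne to outrun dimerisation.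

**Step 5**
Reactants: 13 5-ethoxy-6,6-dimethyl-3-[(triisopropylsilyl)oxy]-2-(2,4,6-trimethoxybenzyl)cyclohexa-2,4-dien-1-one
Product: 14 3,5-dihydroxy-4,4-dimethyl-2-(2,4,6-trimethoxybenzyl)cyclohexa-2,5-dien-1-one (enol form of 2,2-dimethyl-4-(2,4,6-trimethoxybenzyl)cyclohexane-1,3,5-trione)
Conditions: 2 M HCl, THF, 40 °C
Reagents that add atoms: water, O
Why: Acid hydrolysis of the silyl enol ether and of the vinylogous ethyl ester (enol ether hydrolysis) is driven by formation of the strongly enolised cyclic β-triketone, while the aryl methyl ethers and the benzylic bridge are inert to dilute aqueous acid.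

**Step 6**
Reactants: 14 3,5-dihydroxy-4,4-dimethyl-2-(2,4,6-trimethoxybenzyl)cyclohexa-2,5-dien-1-one
Product: 16 2-acetyl-6-(3-acetyl-2,4,6-trimethoxybenzyl)-3,5-dihydroxy-4,4-dimethylcyclohexa-2,5-dien-1-one, via difluoroboron chelate 15 (not isolated)
Conditions: Ac2O (4 equiv), BF3·OEt2 (3 equiv), CH2Cl2, 0 °C → rt; then NaOAc, EtOH–H2O, 60 °C
Reagents that add atoms: acetic anhydride, CC(=O)OC(C)=O
Why: Friedel–Crafts acetylation with Ac2O and BF3 C-acylates an enolised cyclic 1,3-dione at the carbon between its carbonyls (B5, the only ring B carbon still bearing hydrogen) and a phloroglucinol trimethyl ether at a ring CH (the two free arene positions are equivalent by symmetry, and the first acetyl group deactivates the arene towards a second), the ring B acetyl-dione being held as difluoroboron chelate 15 until NaOAc hydrolyses it.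

**Step 7**
Reactants: 16 2-acetyl-6-(3-acetyl-2,4,6-trimethoxybenzyl)-3,5-dihydroxy-4,4-dimethylcyclohexa-2,5-dien-1-one
Product: 18 2-acetyl-6-(3-acetyl-2,4-dihydroxy-6-methoxybenzyl)-3,5-dihydroxy-4,4-dimethylcyclohexa-2,5-dien-1-one, via tris(dichloroboryl) ether 17 (not isolated)
Conditions: BCl3 (5 equiv), CH2Cl2, −78 °C → rt; then H2O
Reagents that add atoms: none
Why: In this chelation-directed ether cleavage BCl3 bound to the aryl ketone carbonyl cleaves the two methoxy groups ortho to it through six-membered chelates, whereas the remaining methoxy group, para to the ketone and next to the bridge, has no carbonyl neighbour and should survive, and water then frees the phenols and the ring B enols from boron.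

**Compound list**

1 | 2-(2,4,6-trimethoxyphenyl)acetic acid | COc1cc(OC)c(CC(=O)O)c(OC)c1 | starting material
2 | methyl 2-(2,4,6-trimethoxyphenyl)acetate | COC(=O)Cc1c(OC)cc(OC)cc1OC | intermediate
3 | lithium 1,1-dibromo-3-(2,4,6-trimethoxyphenyl)prop-1-en-2-olate | [Li+].[O-]C(Cc1c(OC)cc(OC)cc1OC)=C(Br)Br | intermediate
4 | lithium 3-(2,4,6-trimethoxyphenyl)prop-1-yn-1-olate | [Li+].[O-]C#CCc1c(OC)cc(OC)cc1OC | intermediate
5 | triisopropyl{[3-(2,4,6-trimethoxyphenyl)prop-1-yn-1-yl]oxy}silane | CC(C)[Si](OC#CCc1c(OC)cc(OC)cc1OC)(C(C)C)C(C)C | intermediate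
6 | isobutyryl chloride | CC(C)C(Cl)=O | starting material
7 | ethoxyacetylene | CCOC#C | starting material
8 | dimethylketene | CC(C)=C=O | intermediate
9 | 3-ethoxy-4,4-dimethylcyclobut-2-en-1-one | CCOC1=CC(=O)C1(C)C | intermediate
10 | 3-ethoxy-4-methylpenta-1,3-dien-1-one | CCOC(C=C=O)=C(C)C | intermediate
11 | 4-(1-ethoxy-2-methylprop-1-en-1-yl)-3-[(triisopropylsilyl)oxy]-2-(2,4,6-trimethoxybenzyl)cyclobut-2-en-1-one (racemic) | CCOC(=C(C)C)C1C(=O)C(Cc2c(OC)cc(OC)cc2OC)=C1O[Si](C(C)C)(C(C)C)C(C)C | intermediate
12 | (3E)-5-ethoxy-6-methyl-3-[(triisopropylsilyl)oxy]-2-(2,4,6-trimethoxybenzyl)hepta-1,3,5-trien-1-one | O=C=C(Cc1c(OC)cc(OC)cc1OC)/C(O[Si](C(C)C)(C(C)C)C(C)C)=C\C(OCC)=C(C)C | intermediate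
13 | 5-ethoxy-6,6-dimethyl-3-[(triisopropylsilyl)oxy]-2-(2,4,6-trimethoxybenzyl)cyclohexa-2,4-dien-1-one | O=C1C(Cc2c(OC)cc(OC)cc2OC)=C(O[Si](C(C)C)(C(C)C)C(C)C)C=C(OCC)C1(C)C | intermediate
14 | 3,5-dihydroxy-4,4-dimethyl-2-(2,4,6-trimethoxybenzyl)cyclohexa-2,5-dien-1-one | COc1cc(OC)c(CC2=C(O)C(C)(C)C(O)=CC2=O)c(OC)c1 | intermediate
15 | difluoroboron chelate of 16 (boron bound to the ring B acetyl oxygen and the B4 oxygen) | CC1=[O+][B-](F)(F)OC2=C1C(=O)C(Cc3c(OC)cc(OC)c(C(C)=O)c3OC)=C(O)C2(C)C | intermediate
16 | 2-acetyl-6-(3-acetyl-2,4,6-trimethoxybenzyl)-3,5-dihydroxy-4,4-dimethylcyclohexa-2,5-dien-1-one | COc1cc(OC)c(C(C)=O)c(OC)c1CC1=C(O)C(C)(C)C(O)=C(C(C)=O)C1=O | intermediate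
17 | tris(dichloroboryl) ether of 18 before work-up (OBCl2 groups on the two phenol oxygens of ring A and on the B4 oxygen) | COc1cc(OB(Cl)Cl)c(C(C)=O)c(OB(Cl)Cl)c1CC1=C(O)C(C)(C)C(OB(Cl)Cl)=C(C(C)=O)C1=O | intermediate
18 | 2-acetyl-6-(3-acetyl-2,4-dihydroxy-6-methoxybenzyl)-3,5-dihydroxy-4,4-dimethylcyclohexa-2,5-dien-1-one | COc1cc(O)c(C(C)=O)c(O)c1CC1=C(O)C(C)(C)C(O)=C(C(C)=O)C1=O | target

**Step count**

Total: 7 steps. Longest linear sequence: 6 steps (steps 1, 2, 4, 5, 6 and 7, from acid 1).

**Steps most likely to fail**

Step 4 (Proposed new method). The gem-dimethyl cyclobutenone may open only at temperatures where the siloxyalkyne isomerises to a silylketene. The vinylketene may also dimerise, or be lost through a 1,5-hydrogen shift from its inward methyl group, before the alkyne captures it. The fallback builds ring B by known carbonyl condensations; it sets out from ester 2 and returns to the route at trione 14. The sequence of step 2 is run as far as ynolate 4 and quenched with acidic methanol instead of iPr3SiCl, which is the Kowalski homologation in its ester-forming mode and should give methyl 3-(2,4,6-trimethoxyphenyl)propanoate F1. A crossed Claisen condensation of F1 with two equivalents of the lithium enolate of methyl 2,2-dimethyl-3-oxobutanoate (LiN(iPr)2, THF, −78 → 0 °C; the acetyl methyl is the only enolisable site of that keto ester) should give methyl 2,2-dimethyl-3,5-dioxo-7-(2,4,6-trimethoxyphenyl)heptanoate F2. Treating F2 with LiN(iPr)2 (2.2 equiv, THF, −78 °C → rt) should form dilithium 7-methoxy-6,6-dimethyl-7-oxo-1-(2,4,6-trimethoxyphenyl)hepta-2,4-diene-3,5-bis(olate) F3, the dianion of the β-diketone. Its terminal carbanion should attack the ester in an intramolecular Claisen condensation and close the six-membered ring, giving 14 after acidic work-up.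

Step 6. Ring B may be acetylated on oxygen and stop there, and the hindered arene position may react slowly. The strongly acidic medium may also protonate the electron-rich arene at its bridge-bearing carbon and shift the methylene bridge (retro-Friedel–Crafts alkylation) before the arene is deactivated by its acetyl group. The fallback introduces the two acetyl groups separately and without a metal Lewis acid; it sets out from 14 and returns at 16. Acetic acid, N,N'-dicyclohexylcarbodiimide and 4-(dimethylamino)pyridine in CH2Cl2 at rt acylate the enol on oxygen and transfer the acetyl group to carbon (the standard route to 2-acyl-cyclohexane-1,3-diones). This should give 2-acetyl-3,5-dihydroxy-4,4-dimethyl-6-(2,4,6-trimethoxybenzyl)cyclohexa-2,5-dien-1-one F4. The arene of F4 is then acetylated with acetyl trifluoroacetate generated from acetic acid and (CF3CO)2O (CH2Cl2, 0 °C → rt). A work-up with NaHCO3 in aqueous methanol removes any enol esters and should give 16.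

Step 2. The amide bases may deprotonate the benzylic position of the arylacetate faster than LiCHBr2 adds to the ester carbonyl. Base may also isomerise the propargylic product towards an allene, and silylation may occur on carbon. The fallback reaches the same ynolate by oxidation of an acetylide; it sets out from ester 2 and returns at ynolate 4. Reduction with iBu2AlH (toluene, −78 °C) should give 2-(2,4,6-trimethoxyphenyl)acetaldehyde F5. Ohira–Bestmann homologation with dimethyl (1-diazo-2-oxopropyl)phosphonate and K2CO3 in MeOH (0 °C → rt) should give 1,3,5-trimethoxy-2-(prop-2-yn-1-yl)benzene F6. Deprotonation with n-BuLi (THF, −78 °C) gives lithium 3-(2,4,6-trimethoxyphenyl)prop-1-yn-1-ide F7. Oxidation of F7 with LiOOtBu (from tBuOOH and LiN(SiMe3)2, −78 → 0 °C) should deliver ynolate 4, which is silylated with iPr3SiCl as in step 2 to give 5.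

**Further compounds**

F1 | step 4 | methyl 3-(2,4,6-trimethoxyphenyl)propanoate | COC(=O)CCc1c(OC)cc(OC)cc1OC
F2 | step 4 | methyl 2,2-dimethyl-3,5-dioxo-7-(2,4,6-trimethoxyphenyl)heptanoate | COC(=O)C(C)(C)C(=O)CC(=O)CCc1c(OC)cc(OC)cc1OC
F3 | step 4 | dilithium 7-methoxy-6,6-dimethyl-7-oxo-1-(2,4,6-trimethoxyphenyl)hepta-2,4-diene-3,5-bis(olate) | [Li+].[Li+].COC(=O)C(C)(C)C([O-])=CC([O-])=CCc1c(OC)cc(OC)cc1OC
F4 | step 6 | 2-acetyl-3,5-dihydroxy-4,4-dimethyl-6-(2,4,6-trimethoxybenzyl)cyclohexa-2,5-dien-1-one | COc1cc(OC)c(CC2=C(O)C(C)(C)C(O)=C(C(C)=O)C2=O)c(OC)c1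
F5 | step 2 | 2-(2,4,6-trimethoxyphenyl)acetaldehyde | O=CCc1c(OC)cc(OC)cc1OC
F6 | step 2 | 1,3,5-trimethoxy-2-(prop-2-yn-1-yl)benzene | C#CCc1c(OC)cc(OC)cc1OC
F7 | step 2 | lithium 3-(2,4,6-trimethoxyphenyl)prop-1-yn-1-ide | [Li+].[C-]#CCc1c(OC)cc(OC)cc1OC
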